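The synthesis rests on disconnecting the bond between the benzylic CH2 carbon attached to the isobutyryl-bearing ring and C-5 of the central (R)-2-methylbutanoylphloroglucinol ring. This CH2 lies between two free hydroxyls of its own ring, so that ring can be released as an ortho-quinone methide from a dimethylaminomethyl (Mannich) precursor. C-5 is an enol-like carbon flanked by two hydroxyls and is the only unsubstituted ring carbon of the acetyl-ring/central-ring dimer. In one biomimetic operation the quinone methide is generated and captured by conjugate addition and rearomatisation, joining a 13-carbon electrophile to the unprotected 22-carbon dimer and completing the trimer.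

Key step: step 13

Remark: the side-chain stereocentre of the target is (R); it is taken unchanged from (R)-2-methylbutanoic acid (13), assumed to be commercially available in high enantiomeric purity.

Step 1
Reactants: 1 2-methylbenzene-1,3,5-triol (2,4,6-trihydroxytoluene)
Product: 2 1-(2,4,6-trihydroxy-3-methylphenyl)ethan-1-one
Conditions: AcCl (1.05 equiv), AlCl3 (4 equiv), PhNO2/CH2Cl2, 0 → 40 °C; then ice/2 M HCl
Reagents that add atoms: acetyl chloride, CC(Cl)=O
Why: Friedel–Crafts C-acylation of a symmetrical triol whose two free ring positions are equivalent, so only one mono-ketone can form, and the first acyl group deactivates the ring towards a second.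

Step 2
Reactants: 2 1-(2,4,6-trihydroxy-3-methylphenyl)ethan-1-one
Product: 3 1-[2-hydroxy-4,6-bis(methoxymethoxy)-3-methylphenyl]ethan-1-one
Conditions: MOMCl (2.1 equiv), i-Pr2NEt (2.5 equiv), CH2Cl2, 0 °C
Reagents that add atoms: chloromethyl methyl ether, COCCl
Why: O-alkylation (MOM ether formation) should take the most acidic 4-OH and the less hindered 6-OH, while the 2-OH, pressed by the 3-methyl group into a strong hydrogen bond with the ketone, stays free.

Step 3
Reactants: 3 1-[2-hydroxy-4,6-bis(methoxymethoxy)-3-methylphenyl]ethan-1-one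
Product: 4 1-[2-methoxy-4,6-bis(methoxymethoxy)-3-methylphenyl]ethan-1-one
Conditions: MeI (3 equiv), K2CO3 (2 equiv), DMF, 40 °C
Reagents that add atoms: iodomethane, CI
Why: Williamson O-methylation of the remaining chelated phenol under forcing carbonate conditions; the MOM acetals are stable to base and carbonate does not C-alkylate the ketone.

Step 4
Reactants: 4 1-[2-methoxy-4,6-bis(methoxymethoxy)-3-methylphenyl]ethan-1-one
Product: 5 1-(4,6-dihydroxy-2-methoxy-3-methylphenyl)ethan-1-one
Conditions: 3 M aq. HCl (cat.), MeOH, 50 °C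
Reagents that add atoms: none
Why: Acid-catalysed acetal exchange (MOM cleavage) with methanol as formaldehyde acceptor; the aryl methyl ether and ketone are inert and the acyl-deactivated ring should resist hydroxymethylation.

Step 5
Reactants: 5 1-(4,6-dihydroxy-2-methoxy-3-methylphenyl)ethan-1-one
Product: 6 1-{5-[(dimethylamino)methyl]-4,6-dihydroxy-2-methoxy-3-methylphenyl}ethan-1-one
Conditions: Me2NCH2NMe2 (2 equiv), CH2Cl2, 0 °C → rt, inverse addition of 5; volatiles removed in vacuo
Reagents that add atoms: bis(dimethylamino)methane, CN(C)CN(C)C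
Why: Phenolic Mannich reaction at the only unsubstituted ring carbon, which lies between two hydroxyls; the acidic phenol ionises the aminal to the iminium ion and excess aminal suppresses methylene-bis dimer formation.

Step 6
Reactants: 1 2-methylbenzene-1,3,5-triol
Product: 7 2-methyl-1-(2,4,6-trihydroxy-3-methylphenyl)propan-1-one
Conditions: i-PrCOCl (1.05 equiv), AlCl3 (4 equiv), PhNO2/CH2Cl2, 0 → 40 °C; then ice/2 M HCl
Reagents that add atoms: 2-methylpropanoyl chloride, CC(C)C(Cl)=O
Why: Friedel–Crafts C-acylation, regiochemically unambiguous for the same symmetry reason as in step 1.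

Step 7
Reactants: 7 2-methyl-1-(2,4,6-trihydroxy-3-methylphenyl)propan-1-one
Product: 8 1-[2-hydroxy-4,6-bis(methoxymethoxy)-3-methylphenyl]-2-methylpropan-1-one
Conditions: MOMCl (2.1 equiv), i-Pr2NEt (2.5 equiv), CH2Cl2, 0 °C
Reagents that add atoms: chloromethyl methyl ether, COCCl
Why: O-alkylation (MOM ether formation) with the same selectivity argument as step 2, leaving the buttressed, chelated 2-OH free.

Step 8
Reactants: 8 1-[2-hydroxy-4,6-bis(methoxymethoxy)-3-methylphenyl]-2-methylpropan-1-one
Product: 9 1-[2-methoxy-4,6-bis(methoxymethoxy)-3-methylphenyl]-2-methylpropan-1-one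
Conditions: MeI (3 equiv), K2CO3 (2 equiv), DMF, 40 °C
Reagents that add atoms: iodomethane, CI
Why: Williamson O-methylation of the chelated phenol; the MOM ethers and the hindered ketone are untouched by carbonate.

Step 9
Reactants: 9 1-[2-methoxy-4,6-bis(methoxymethoxy)-3-methylphenyl]-2-methylpropan-1-one
Product: 10 1-(4,6-dihydroxy-2-methoxy-3-methylphenyl)-2-methylpropan-1-one
Conditions: 3 M aq. HCl (cat.), MeOH, 50 °C
Reagents that add atoms: none
Why: Acid-catalysed MOM cleavage by acetal exchange with methanol; the methyl ether and ketone survive.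

Step 10
Reactants: 10 1-(4,6-dihydroxy-2-methoxy-3-methylphenyl)-2-methylpropan-1-one
Product: 11 1-{5-[(dimethylamino)methyl]-4,6-dihydroxy-2-methoxy-3-methylphenyl}-2-methylpropan-1-one
Conditions: Me2NCH2NMe2 (2 equiv), CH2Cl2, 0 °C → rt, inverse addition of 10; volatiles removed in vacuo
Reagents that add atoms: bis(dimethylamino)methane, CN(C)CN(C)C
Why: Phenolic Mannich reaction at the single free ring carbon between two hydroxyls, installing the benzylic carbon together with its leaving group.

Step 11
Reactants: 12 phloroglucinol (benzene-1,3,5-triol); 13 (R)-2-methylbutanoic acid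
Product: 15 (2R)-2-methyl-1-(2,4,6-trihydroxyphenyl)butan-1-one, via (R)-2-methylbutanoyl chloride 14 (not isolated)
Conditions: 13, (COCl)2 (1.05 equiv), cat. DMF, CH2Cl2, 0 °C → rt, concentrate cold; then 12 (1.2 equiv), AlCl3 (4 equiv), PhNO2/CH2Cl2, 0 °C → rt; ice/2 M HCl
Reagents that add atoms: none
Why: Base-free acid chloride formation followed by Friedel–Crafts acylation of phloroglucinol; no stereocentre is created, and the (R)-centre from 13 should be preserved because no amine base is present to form a ketene and the temperature is kept low.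

Step 12
Reactants: 6 1-{5-[(dimethylamino)methyl]-4,6-dihydroxy-2-methoxy-3-methylphenyl}ethan-1-one; 15 (2R)-2-methyl-1-(2,4,6-trihydroxyphenyl)butan-1-one
Product: 17 (2R)-1-{3-[(3-acetyl-2,6-dihydroxy-4-methoxy-5-methylphenyl)methyl]-2,4,6-trihydroxyphenyl}-2-methylbutan-1-one, via acetyl-ring ortho-quinone methide 16 (not isolated)
Conditions: 15 (3 equiv), 6 (1 equiv, added slowly), 1,4-dioxane, 80 °C, slow N2 sweep; excess 15 recovered
Reagents that add atoms: none
Why: Thermal loss of dimethylamine from the zwitterionic Mannich base gives ortho-quinone methide 16, which is C-alkylated in a Michael (Friedel–Crafts-type) addition by one of the two equivalent ring CH positions of 15; the excess of 15 limits double alkylation.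

Step 13
Reactants: 17 (2R)-1-{3-[(3-acetyl-2,6-dihydroxy-4-methoxy-5-methylphenyl)methyl]-2,4,6-trihydroxyphenyl}-2-methylbutan-1-one; 11 1-{5-[(dimethylamino)methyl]-4,6-dihydroxy-2-methoxy-3-methylphenyl}-2-methylpropan-1-one
Product: 19 (2R)-1-{3-[(3-acetyl-2,6-dihydroxy-4-methoxy-5-methylphenyl)methyl]-5-{[2,6-dihydroxy-4-methoxy-3-methyl-5-(2-methylpropanoyl)phenyl]methyl}-2,4,6-trihydroxyphenyl}-2-methylbutan-1-one, via isobutyryl-ring ortho-quinone methide 18 (not isolated)
Conditions: 17 (1.0 equiv), 11 (1.2 equiv, in portions), 1,4-dioxane, 90 °C, slow N2 sweep; dilute HCl wash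
Reagents that add atoms: none
Why: Mannich base 11 exists largely as an ammonium phenolate and should lose dimethylamine on warming (E1cB-type 1,4-elimination) to give ortho-quinone methide 18, whose exocyclic methylene is attacked in a conjugate fashion by C-5 of the central ring of 17, an enol carbon flanked by two hydroxyls; tautomerisation then restores both aromatic rings and makes the C–C bond formation irreversible. The closest known reaction type is the Mannich-base/ortho-quinone methide alkylation used to build unsymmetrical methylene-bis-acylphloroglucinols, which also mirrors the presumed biosynthetic methylene bridging. No ring is closed and no stereocentre is created; the (R)-centre of the 2-methylbutanoyl chain should stay intact because under these weakly basic conditions the ketone is part of a chelated phenol/phenolate that does not enolise towards the side chain. The step needs site selectivity, C- over O-alkylation and integrity of the existing methylene bridge: C-5 is the only unsubstituted aromatic carbon of 17, O-adducts of 18 revert to 18 whereas the C-adduct aromatises, and 18 cannot alkylate its own fully substituted ring. Retro-Michael scrambling of the existing bridge is limited by sweeping out dimethylamine and keeping the temperature moderate.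

Compound list
1 | 2-methylbenzene-1,3,5-triol (2,4,6-trihydroxytoluene) | Cc1c(O)cc(O)cc1O | starting material
2 | 1-(2,4,6-trihydroxy-3-methylphenyl)ethan-1-one | CC(=O)c1c(O)c(C)c(O)cc1O | intermediate
3 | 1-[2-hydroxy-4,6-bis(methoxymethoxy)-3-methylphenyl]ethan-1-one | CC(=O)c1c(O)c(C)c(OCOC)cc1OCOC | intermediate
4 | 1-[2-methoxy-4,6-bis(methoxymethoxy)-3-methylphenyl]ethan-1-one | CC(=O)c1c(OC)c(C)c(OCOC)cc1OCOC | intermediate
5 | 1-(4,6-dihydroxy-2-methoxy-3-methylphenyl)ethan-1-one | CC(=O)c1c(OC)c(C)c(O)cc1O | intermediate
6 | 1-{5-[(dimethylamino)methyl]-4,6-dihydroxy-2-methoxy-3-methylphenyl}ethan-1-one | CC(=O)c1c(OC)c(C)c(O)c(CN(C)C)c1O | intermediate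
7 | 2-methyl-1-(2,4,6-trihydroxy-3-methylphenyl)propan-1-one | CC(C)C(=O)c1c(O)c(C)c(O)cc1O | intermediate
8 | 1-[2-hydroxy-4,6-bis(methoxymethoxy)-3-methylphenyl]-2-methylpropan-1-one | CC(C)C(=O)c1c(O)c(C)c(OCOC)cc1OCOC | intermediate
9 | 1-[2-methoxy-4,6-bis(methoxymethoxy)-3-methylphenyl]-2-methylpropan-1-one | CC(C)C(=O)c1c(OC)c(C)c(OCOC)cc1OCOC | intermediate
10 | 1-(4,6-dihydroxy-2-methoxy-3-methylphenyl)-2-methylpropan-1-one | CC(C)C(=O)c1c(OC)c(C)c(O)cc1O | intermediate
11 | 1-{5-[(dimethylamino)methyl]-4,6-dihydroxy-2-methoxy-3-methylphenyl}-2-methylpropan-1-one | CC(C)C(=O)c1c(OC)c(C)c(O)c(CN(C)C)c1O | intermediate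
12 | phloroglucinol (benzene-1,3,5-triol) | Oc1cc(O)cc(O)c1 | starting material
13 | (R)-2-methylbutanoic acid | CC[C@@H](C)C(=O)O | starting material
14 | (R)-2-methylbutanoyl chloride | CC[C@@H](C)C(Cl)=O | intermediate
15 | (2R)-2-methyl-1-(2,4,6-trihydroxyphenyl)butan-1-one | CC[C@@H](C)C(=O)c1c(O)cc(O)cc1O | intermediate
16 | acetyl-ring ortho-quinone methide, 4-acetyl-5-hydroxy-3-methoxy-2-methyl-6-methylidenecyclohexa-2,4-dien-1-one | C=C1C(=O)C(C)=C(OC)C(C(C)=O)=C1O | intermediate
17 | (2R)-1-{3-[(3-acetyl-2,6-dihydroxy-4-methoxy-5-methylphenyl)methyl]-2,4,6-trihydroxyphenyl}-2-methylbutan-1-one | CC[C@@H](C)C(=O)c1c(O)c(Cc2c(O)c(C)c(OC)c(C(C)=O)c2O)c(O)cc1O | intermediate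
18 | isobutyryl-ring ortho-quinone methide, 5-hydroxy-3-methoxy-2-methyl-6-methylidene-4-(2-methylpropanoyl)cyclohexa-2,4-dien-1-one | C=C1C(=O)C(C)=C(OC)C(C(=O)C(C)C)=C1O | intermediate
19 | (2R)-1-{3-[(3-acetyl-2,6-dihydroxy-4-methoxy-5-methylphenyl)methyl]-5-{[2,6-dihydroxy-4-methoxy-3-methyl-5-(2-methylpropanoyl)phenyl]methyl}-2,4,6-trihydroxyphenyl}-2-methylbutan-1-one | CC[C@@H](C)C(=O)c1c(O)c(Cc2c(O)c(C)c(OC)c(C(C)=O)c2O)c(O)c(Cc2c(O)c(C)c(OC)c(C(=O)C(C)C)c2O)c1O | target

Total step count: 13. Longest linear sequence: 7 steps (steps 1, 2, 3, 4, 5, 12, 13).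

Steps most likely to fail

Step 13. The existing methylene bridge of 17 may be scrambled by amine-promoted retro-Michael cleavage at the reaction temperature, and reversible O-capture or oligomerisation of the quinone methide may outrun C–C bond formation. The fallback replaces the thermal, amine-releasing generation by an acid-catalysed Friedel–Crafts benzylation with an amine-free electrophile. It sets out from 11, which with MeI in THF at rt should give the trimethylammonium iodide F1. Warming F1 in MeOH with NaHCO3 should give the benzylic methyl ether, 1-[4,6-dihydroxy-2-methoxy-5-(methoxymethyl)-3-methylphenyl]-2-methylpropan-1-one F2, by methanol capture of the quinone methide. F2 and 17 with catalytic TsOH in MeCN/CH2Cl2 at rt should then form the same CH2–C-5 bond and come back to the route at 19.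

Step 2. Site selection between the two ortho hydroxyls (2-OH against 6-OH) may be poor, and over-protection may occur; step 7 carries the same hazard. The fallback replaces kinetic O-alkylation by chelation-directed dealkylation. It sets out from 2, which with BnBr and K2CO3 in DMF should give the tris(benzyl ether), 1-[2,4,6-tris(benzyloxy)-3-methylphenyl]ethan-1-one F3. BCl3 (1 equiv, CH2Cl2, −78 °C) should cleave the benzyl ether that is ortho to the carbonyl and twisted out of the ring plane by the flanking methyl group, giving 1-[4,6-bis(benzyloxy)-2-hydroxy-3-methylphenyl]ethan-1-one F4. O-Methylation (MeI, K2CO3, DMF) should give 1-[4,6-bis(benzyloxy)-2-methoxy-3-methylphenyl]ethan-1-one F5, and hydrogenolysis (H2, Pd/C, EtOAc) comes back to the route at 5.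

Step 11. The enantiomeric purity may erode through ketene or enol formation from the acyl chloride or acylium ion under the strong Lewis acid. The fallback replaces electrophilic acylation by nucleophilic acylation of a Weinreb amide. It sets out from 13 and 12. Acid 13 with MeNHOMe·HCl and EDC/HOBt should give the Weinreb amide, (2R)-N-methoxy-N,2-dimethylbutanamide F6. Phloroglucinol 12 with MOMCl/NaH should give 1,3,5-tris(methoxymethoxy)benzene F7. Lithiation of F7 (n-BuLi, THF, 0 °C) and addition of F6 at −78 °C should give (2R)-2-methyl-1-[2,4,6-tris(methoxymethoxy)phenyl]butan-1-one F8, and HCl/MeOH at 40 °C comes back to the route at 15.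

Further compounds
F1 | step 13 | {[2,6-dihydroxy-4-methoxy-3-methyl-5-(2-methylpropanoyl)phenyl]methyl}trimethylammonium iodide | CC(C)C(=O)c1c(OC)c(C)c(O)c(C[N+](C)(C)C)c1O.[I-]
F2 | step 13 | 1-[4,6-dihydroxy-2-methoxy-5-(methoxymethyl)-3-methylphenyl]-2-methylpropan-1-one | CC(C)C(=O)c1c(OC)c(C)c(O)c(COC)c1O
F3 | step 2 | 1-[2,4,6-tris(benzyloxy)-3-methylphenyl]ethan-1-one | CC(=O)c1c(OCc2ccccc2)c(C)c(OCc2ccccc2)cc1OCc1ccccc1
F4 | step 2 | 1-[4,6-bis(benzyloxy)-2-hydroxy-3-methylphenyl]ethan-1-one | CC(=O)c1c(O)c(C)c(OCc2ccccc2)cc1OCc1ccccc1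
F5 | step 2 | 1-[4,6-bis(benzyloxy)-2-methoxy-3-methylphenyl]ethan-1-one | CC(=O)c1c(OC)c(C)c(OCc2ccccc2)cc1OCc1ccccc1
F6 | step 11 | (2R)-N-methoxy-N,2-dimethylbutanamide | CC[C@@H](C)C(=O)N(C)OC
F7 | step 11 | 1,3,5-tris(methoxymethoxy)benzene | COCOc1cc(OCOC)cc(OCOC)c1
F8 | step 11 | (2R)-2-methyl-1-[2,4,6-tris(methoxymethoxy)phenyl]butan-1-one | CC[C@@H](C)C(=O)c1c(OCOC)cc(OCOC)cc1OCOC
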